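The tetrahydrofuran is disconnected at the O1–C2 bond. The design uses the fact that ring A on C2 lies cis to the C3 methyl group whereas ring B on C5 lies trans to the C4 methyl group: when both benzylic oxygens are first installed with the same anti sense by Felkin-type hydride additions, one inversion at C2 during ring closure produces exactly this pattern. In a single operation, hydride reduction of the C5 aryl ketone sets C5 and the alkoxide so formed displaces a C2 mesylate, closing the ring. The precursor is an acyclic γ-keto mesylate with the two methyl groups in place, ring A as its electron-poor tosylate and ring B as its benzyl ether.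

Key step: step 11

Locants: in the Why lines the tetrahydrofuran is numbered O1, C2 (ring A), C3, C4, C5 (ring B), and the open-chain intermediates use the same numbers; the side chain carbons are C7'' (benzylic, ring C) and C8'' (ether carbon). Compound names carry their own systematic locants. Ts = 4-methylbenzenesulfonyl, Ms = methanesulfonyl.

Assumption: the sense of the quinidine-mediated methanolysis (acid on the R carbon, ester on the S carbon) is taken by analogy with cyclic meso anhydrides; should the antipodal hemiester form, quinine replaces quinidine and nothing else changes.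

Step 1
Reactants: 1 meso-2,3-dimethylsuccinic acid
Product: 2 meso-2,3-dimethylsuccinic anhydride
Conditions: AcCl, reflux; evaporation
Reagents that add atoms: none
Why: Cyclodehydration of a 1,4-diacid by an acyl chloride gives the five-membered anhydride, and without base the two α-carbons keep the meso (cis) configuration.

Step 2
Reactants: 2 meso-2,3-dimethylsuccinic anhydride
Product: 3 (2R,3S)-4-methoxy-2,3-dimethyl-4-oxobutanoic acid
Conditions: quinidine (1.1 equiv), MeOH (3 equiv), toluene, −55 °C; aq. HCl work-up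
Reagents that add atoms: methanol, CO
Why: Cinchona-alkaloid-mediated desymmetrising methanolysis of a meso anhydride, in which the chiral amine–methanol complex opens one of the two enantiotopic carbonyl groups and so fixes both methyl-bearing carbons (later C3 = R, C4 = S).

Step 3
Reactants: 3 (2R,3S)-4-methoxy-2,3-dimethyl-4-oxobutanoic acid
Product: 4 methyl (2S,3R)-4-[methoxy(methyl)amino]-2,3-dimethyl-4-oxobutanoate
Conditions: MeNH(OMe)·HCl, EDC·HCl, HOBt, N-methylmorpholine, CH2Cl2, 0 °C → rt
Reagents that add atoms: N,O-dimethylhydroxylamine hydrochloride, CNOC.Cl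
Why: Carbodiimide amide coupling to the Weinreb amide; the mild activation avoids an acid chloride, so neither acyl interchange between the two termini (which would erode enantiomeric purity) nor α-epimerisation is expected.

Step 4
Reactants: 5 4-bromo-2-methoxyphenol; 6 p-toluenesulfonyl chloride
Product: 7 4-bromo-2-methoxyphenyl 4-methylbenzenesulfonate
Conditions: Et3N, DMAP (cat.), CH2Cl2, 0 °C → rt
Reagents that add atoms: none
Why: O-Sulfonylation of a phenol; the tosylate tolerates organomagnesium and hydride reagents and makes ring A electron-poor for the later displacement at C2.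

Step 5
Reactants: 7 4-bromo-2-methoxyphenyl 4-methylbenzenesulfonate; 4 methyl (2S,3R)-4-[methoxy(methyl)amino]-2,3-dimethyl-4-oxobutanoate
Product: 9 methyl (2S,3R)-4-[3-methoxy-4-(tosyloxy)phenyl]-2,3-dimethyl-4-oxobutanoate, via arylmagnesium bromide 8 (not isolated)
Conditions: 7, Mg, LiCl, THF, 0 °C → rt; then 4, THF, −20 → 0 °C; aq. NH4Cl
Reagents that add atoms: none
Why: LiCl-promoted magnesium insertion leaves the aryl sulfonate intact, and the Grignard reagent adds once to the Weinreb amide (Weinreb ketone synthesis) through a chelated tetrahedral intermediate, faster than to the α-branched methyl ester and without enolising the α-carbons.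

Step 6
Reactants: 9 methyl (2S,3R)-4-[3-methoxy-4-(tosyloxy)phenyl]-2,3-dimethyl-4-oxobutanoate
Product: 11 (3S,4R,5R)-5-[3-methoxy-4-(tosyloxy)phenyl]-3,4-dimethyloxolan-2-one, via hydroxy ester 10 (not isolated)
Conditions: LiBH(s-Bu)3, THF, −78 °C; AcOH quench; then p-TsOH (cat.), CH2Cl2, rt
Reagents that add atoms: none
Why: Felkin–Anh reduction of an α-branched aryl ketone with a bulky borohydride: hydride attacks anti to the ester-bearing branch on C3 and past the C3 hydrogen, setting C2 as R (2,3-anti), and the γ-hydroxy ester then lactonises under acid catalysis with no change at any stereocentre.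

Step 7
Reactants: 11 (3S,4R,5R)-5-[3-methoxy-4-(tosyloxy)phenyl]-3,4-dimethyloxolan-2-one
Product: 12 (2S,3R,4R)-4-hydroxy-N-methoxy-4-[3-methoxy-4-(tosyloxy)phenyl]-N,2,3-trimethylbutanamide
Conditions: MeNH(OMe)·HCl, AlMe3, CH2Cl2, 0 °C → rt; aq. KNaC4H4O6 (potassium sodium tartrate); used at once
Reagents that add atoms: N,O-dimethylhydroxylamine hydrochloride, CNOC.Cl
Why: Aluminium-amide aminolysis of a lactone (Weinreb amide formation) is non-basic, so the α-carbon should not epimerise, and the carbinol carbon is not involved.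

Step 8
Reactants: 12 (2S,3R,4R)-4-hydroxy-N-methoxy-4-[3-methoxy-4-(tosyloxy)phenyl]-N,2,3-trimethylbutanamide
Product: 13 (1R,2R,3S)-4-[methoxy(methyl)amino]-1-[3-methoxy-4-(tosyloxy)phenyl]-2,3-dimethyl-4-oxobutyl methanesulfonate
Conditions: Ms2O, Et3N, CH2Cl2, −30 → 0 °C; cold work-up, used crude
Reagents that add atoms: methanesulfonic anhydride, CS(=O)(=O)OS(C)(=O)=O
Why: O-Sulfonylation of the secondary alcohol with retention at C2; the anhydride keeps chloride out of the flask and the tosyloxy group para to C2 disfavours ionisation, so the benzylic mesylate should survive cold handling.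

Step 9
Reactants: 5 4-bromo-2-methoxyphenol
Product: 14 1-(benzyloxy)-4-bromo-2-methoxybenzene
Conditions: BnBr, K2CO3, DMF, rt
Reagents that add atoms: benzyl bromide, BrCc1ccccc1
Why: Williamson ether synthesis on a phenoxide.

Step 10
Reactants: 14 1-(benzyloxy)-4-bromo-2-methoxybenzene; 13 (1R,2R,3S)-4-[methoxy(methyl)amino]-1-[3-methoxy-4-(tosyloxy)phenyl]-2,3-dimethyl-4-oxobutyl methanesulfonate
Product: 16 (1R,2R,3S)-4-[4-(benzyloxy)-3-methoxyphenyl]-1-[3-methoxy-4-(tosyloxy)phenyl]-2,3-dimethyl-4-oxobutyl methanesulfonate, via arylmagnesium bromide 15 (not isolated)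
Conditions: 14, Mg, THF, rt; then 13, THF, −40 → −10 °C; cold aq. NH4Cl; used without delay
Reagents that add atoms: none
Why: Weinreb ketone synthesis: the aryl Grignard reagent adds to the amide carbonyl at low temperature, the magnesium-chelated hemiaminal releases the ketone only on quenching, and the hindered secondary sulfonate is not attacked by the organomagnesium under these conditions.

Step 11
Reactants: 16 (1R,2R,3S)-4-[4-(benzyloxy)-3-methoxyphenyl]-1-[3-methoxy-4-(tosyloxy)phenyl]-2,3-dimethyl-4-oxobutyl methanesulfonate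
Product: 18 4-[(2S,3R,4S,5S)-5-[4-(benzyloxy)-3-methoxyphenyl]-3,4-dimethyloxolan-2-yl]-2-methoxyphenyl 4-methylbenzenesulfonate, via lithium alkoxide 17 (not isolated)
Conditions: LiBH(s-Bu)3 (1.15 equiv), THF, −78 °C → rt; aq. NH4Cl
Reagents that add atoms: none
Why: Reduction-triggered intramolecular Williamson etherification: the bulky borohydride adds to the C5 carbonyl in the Felkin–Anh sense, anti to the C3-bearing branch on C4 and past the C4 hydrogen, so the new C5–H bond is set with the 4,5-anti (5S) configuration under control of the C4 stereocentre. On warming, the lithium alkoxide attacks C2 from the face opposite the mesylate in a 5-exo-tet closure that forms the O1–C2 bond with inversion (2R to 2S), so C2 is dictated by the stereospecific SN2 event and the carbinol set in step 6. The closest known reaction types are the hydride-induced cyclisation of γ-halo and γ-sulfonyloxy ketones to tetrahydrofurans and the base-mediated closure of 1,4-diol monosulfonates. The step needs facial selectivity at C5, which the size of the hydride and the α-branch provide, and SN2 rather than SN1 or E2 behaviour at benzylic C2, which the internal nucleophile, the low temperature and the tosyloxy group para to C2 (a poor cation stabiliser) provide. Chemoselectivity follows from the much faster reduction of the ketone than hydride attack on the hindered secondary sulfonate or on the aryl sulfonate, so only a slight excess of reagent is used.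

Step 12
Reactants: 18 4-[(2S,3R,4S,5S)-5-[4-(benzyloxy)-3-methoxyphenyl]-3,4-dimethyloxolan-2-yl]-2-methoxyphenyl 4-methylbenzenesulfonate
Product: 19 4-[(2S,3R,4S,5S)-5-(4-hydroxy-3-methoxyphenyl)-3,4-dimethyloxolan-2-yl]-2-methoxyphenyl 4-methylbenzenesulfonate
Conditions: H2 (1 atm), Pd/C (10%), EtOAc, rt
Reagents that add atoms: none
Why: Hydrogenolysis of the benzyl aryl ether; the aryl tosylate is inert and the cyclic dibenzylic ether is cleaved far more slowly, so the reaction is stopped once the benzyl ether is consumed.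

Step 13
Reactants: 19 4-[(2S,3R,4S,5S)-5-(4-hydroxy-3-methoxyphenyl)-3,4-dimethyloxolan-2-yl]-2-methoxyphenyl 4-methylbenzenesulfonate; 20 ethyl (S)-lactate
Product: 21 ethyl (2R)-2-{2-methoxy-4-[(2S,3S,4R,5S)-5-[3-methoxy-4-(tosyloxy)phenyl]-3,4-dimethyloxolan-2-yl]phenoxy}propanoate
Conditions: PPh3, DIAD, THF, 0 °C → rt
Reagents that add atoms: none
Why: Mitsunobu etherification of a phenol with a secondary α-hydroxy ester proceeds by SN2 at the activated carbinol carbon, so the (S)-lactate delivers the (R)-aryloxy centre C8''.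

Step 14
Reactants: 21 ethyl (2R)-2-{2-methoxy-4-[(2S,3S,4R,5S)-5-[3-methoxy-4-(tosyloxy)phenyl]-3,4-dimethyloxolan-2-yl]phenoxy}propanoate
Product: 22 (2R)-N-methoxy-2-{2-methoxy-4-[(2S,3S,4R,5S)-5-[3-methoxy-4-(tosyloxy)phenyl]-3,4-dimethyloxolan-2-yl]phenoxy}-N-methylpropanamide
Conditions: MeNH(OMe)·HCl, i-PrMgCl, THF, −20 → −10 °C
Reagents that add atoms: N,O-dimethylhydroxylamine hydrochloride, CNOC.Cl
Why: Direct ester-to-Weinreb-amide conversion by the chloromagnesium amide formed in the flask, at a temperature where an α-aryloxy ester should keep its configuration.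

Step 15
Reactants: 7 4-bromo-2-methoxyphenyl 4-methylbenzenesulfonate; 22 (2R)-N-methoxy-2-{2-methoxy-4-[(2S,3S,4R,5S)-5-[3-methoxy-4-(tosyloxy)phenyl]-3,4-dimethyloxolan-2-yl]phenoxy}-N-methylpropanamide
Product: 24 4-[(2R)-2-{2-methoxy-4-[(2S,3S,4R,5S)-5-[3-methoxy-4-(tosyloxy)phenyl]-3,4-dimethyloxolan-2-yl]phenoxy}propanoyl]-2-methoxyphenyl 4-methylbenzenesulfonate, via arylmagnesium chloride 23 (not isolated)
Conditions: 7, i-PrMgCl·LiCl (1.05 equiv), THF, 0 °C → rt; then 22, THF, −20 → 0 °C; aq. NH4Cl
Reagents that add atoms: none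
Why: Bromine–magnesium exchange with LiCl-complexed isopropylmagnesium chloride, accelerated by the tosyloxy group para to bromine, gives a homogeneous arylmagnesium chloride without touching the sulfonate, and its addition to the Weinreb amide (Weinreb ketone synthesis) stops at the chelated tetrahedral intermediate, which prevents over-addition and shields the α-aryloxy stereocentre from enolisation until the neutral quench.

Step 16
Reactants: 24 4-[(2R)-2-{2-methoxy-4-[(2S,3S,4R,5S)-5-[3-methoxy-4-(tosyloxy)phenyl]-3,4-dimethyloxolan-2-yl]phenoxy}propanoyl]-2-methoxyphenyl 4-methylbenzenesulfonate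
Product: 25 4-[(1S,2R)-1-hydroxy-2-{2-methoxy-4-[(2S,3S,4R,5S)-5-[3-methoxy-4-(tosyloxy)phenyl]-3,4-dimethyloxolan-2-yl]phenoxy}propyl]-2-methoxyphenyl 4-methylbenzenesulfonate
Conditions: Zn(BH4)2, Et2O/THF, −30 → 0 °C
Reagents that add atoms: none
Why: Chelation-controlled (Cram chelate) reduction: zinc bridges the carbonyl and aryl ether oxygens and hydride attacks from the face of the C8'' hydrogen, which should give the erythro (7''S,8''R) alcohol.

Step 17
Reactants: 25 4-[(1S,2R)-1-hydroxy-2-{2-methoxy-4-[(2S,3S,4R,5S)-5-[3-methoxy-4-(tosyloxy)phenyl]-3,4-dimethyloxolan-2-yl]phenoxy}propyl]-2-methoxyphenyl 4-methylbenzenesulfonate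
Product: 26 4-[(2S,3R,4S,5S)-5-{4-[(1S,2R)-1-hydroxy-1-(4-hydroxy-3-methoxyphenyl)propan-2-yl]oxy-3-methoxyphenyl}-3,4-dimethyloxolan-2-yl]-2-methoxyphenol (CNP0171079.3)
Conditions: KOH, MeOH/THF, 60 °C; then aq. NH4Cl to pH 7
Reagents that add atoms: none
Why: Alkaline cleavage of both aryl sulfonates by attack at sulfur frees the two phenols in one operation, while the benzylic ethers and the benzylic alcohol are not expected to react with base at this temperature.

Compound list
1 | meso-2,3-dimethylsuccinic acid, (2R,3S)-2,3-dimethylbutanedioic acid | OC(=O)[C@H](C)[C@H](C)C(=O)O | starting material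
2 | meso-2,3-dimethylsuccinic anhydride, (3R,4S)-3,4-dimethyloxolane-2,5-dione, methyl groups cis | C[C@H]1C(=O)OC(=O)[C@H]1C | intermediate
3 | (2R,3S)-4-methoxy-2,3-dimethyl-4-oxobutanoic acid, hemiester with the free acid on the R carbon | OC(=O)[C@H](C)[C@H](C)C(=O)OC | intermediate
4 | methyl (2S,3R)-4-[methoxy(methyl)amino]-2,3-dimethyl-4-oxobutanoate | CON(C)C(=O)[C@H](C)[C@H](C)C(=O)OC | intermediate
5 | 4-bromo-2-methoxyphenol | COc1cc(Br)ccc1O | starting material
6 | p-toluenesulfonyl chloride | Cc1ccc(S(=O)(=O)Cl)cc1 | starting material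
7 | 4-bromo-2-methoxyphenyl 4-methylbenzenesulfonate | COc1cc(Br)ccc1OS(=O)(=O)c1ccc(C)cc1 | intermediate
8 | [3-methoxy-4-(tosyloxy)phenyl]magnesium bromide, LiCl adduct, formed in the flask | COc1cc([Mg]Br)ccc1OS(=O)(=O)c1ccc(C)cc1 | intermediate
9 | methyl (2S,3R)-4-[3-methoxy-4-(tosyloxy)phenyl]-2,3-dimethyl-4-oxobutanoate, ring A keto ester | COc1cc(C(=O)[C@H](C)[C@H](C)C(=O)OC)ccc1OS(=O)(=O)c1ccc(C)cc1 | intermediate
10 | methyl (2S,3R,4R)-4-hydroxy-4-[3-methoxy-4-(tosyloxy)phenyl]-2,3-dimethylbutanoate, formed in the flask | COc1cc([C@H](O)[C@H](C)[C@H](C)C(=O)OC)ccc1OS(=O)(=O)c1ccc(C)cc1 | intermediate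
11 | (3S,4R,5R)-5-[3-methoxy-4-(tosyloxy)phenyl]-3,4-dimethyloxolan-2-one, methyl groups cis, aryl trans to the adjacent methyl | COc1cc([C@@H]2OC(=O)[C@@H](C)[C@H]2C)ccc1OS(=O)(=O)c1ccc(C)cc1 | intermediate
12 | (2S,3R,4R)-4-hydroxy-N-methoxy-4-[3-methoxy-4-(tosyloxy)phenyl]-N,2,3-trimethylbutanamide | COc1cc([C@H](O)[C@H](C)[C@H](C)C(=O)N(C)OC)ccc1OS(=O)(=O)c1ccc(C)cc1 | intermediate
13 | (1R,2R,3S)-4-[methoxy(methyl)amino]-1-[3-methoxy-4-(tosyloxy)phenyl]-2,3-dimethyl-4-oxobutyl methanesulfonate | COc1cc([C@H](OS(C)(=O)=O)[C@H](C)[C@H](C)C(=O)N(C)OC)ccc1OS(=O)(=O)c1ccc(C)cc1 | intermediate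
14 | 1-(benzyloxy)-4-bromo-2-methoxybenzene | COc1cc(Br)ccc1OCc1ccccc1 | intermediate
15 | [4-(benzyloxy)-3-methoxyphenyl]magnesium bromide, formed in the flask | COc1cc([Mg]Br)ccc1OCc1ccccc1 | intermediate
16 | keto mesylate, (1R,2R,3S)-4-[4-(benzyloxy)-3-methoxyphenyl]-1-[3-methoxy-4-(tosyloxy)phenyl]-2,3-dimethyl-4-oxobutyl methanesulfonate | COc1cc([C@H](OS(C)(=O)=O)[C@H](C)[C@H](C)C(=O)c2ccc(OCc3ccccc3)c(OC)c2)ccc1OS(=O)(=O)c1ccc(C)cc1 | intermediate
17 | lithium (1S,2S,3R,4R)-1-[4-(benzyloxy)-3-methoxyphenyl]-4-(mesyloxy)-4-[3-methoxy-4-(tosyloxy)phenyl]-2,3-dimethylbutan-1-olate, formed in the flask | [Li+].COc1cc([C@H](OS(C)(=O)=O)[C@H](C)[C@H](C)[C@H]([O-])c2ccc(OCc3ccccc3)c(OC)c2)ccc1OS(=O)(=O)c1ccc(C)cc1 | intermediate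
18 | 4-[(2S,3R,4S,5S)-5-[4-(benzyloxy)-3-methoxyphenyl]-3,4-dimethyloxolan-2-yl]-2-methoxyphenyl 4-methylbenzenesulfonate, ring A cis and ring B trans to the adjacent methyl groups | COc1cc([C@H]2O[C@H](c3ccc(OCc4ccccc4)c(OC)c3)[C@@H](C)[C@H]2C)ccc1OS(=O)(=O)c1ccc(C)cc1 | intermediate
19 | 4-[(2S,3R,4S,5S)-5-(4-hydroxy-3-methoxyphenyl)-3,4-dimethyloxolan-2-yl]-2-methoxyphenyl 4-methylbenzenesulfonate | COc1cc([C@H]2O[C@H](c3ccc(O)c(OC)c3)[C@@H](C)[C@H]2C)ccc1OS(=O)(=O)c1ccc(C)cc1 | intermediate
20 | ethyl (S)-lactate, ethyl (2S)-2-hydroxypropanoate | C[C@H](O)C(=O)OCC | starting material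
21 | ethyl (2R)-2-{2-methoxy-4-[(2S,3S,4R,5S)-5-[3-methoxy-4-(tosyloxy)phenyl]-3,4-dimethyloxolan-2-yl]phenoxy}propanoate | COc1cc([C@H]2O[C@H](c3ccc(O[C@H](C)C(=O)OCC)c(OC)c3)[C@@H](C)[C@H]2C)ccc1OS(=O)(=O)c1ccc(C)cc1 | intermediate
22 | (2R)-N-methoxy-2-{2-methoxy-4-[(2S,3S,4R,5S)-5-[3-methoxy-4-(tosyloxy)phenyl]-3,4-dimethyloxolan-2-yl]phenoxy}-N-methylpropanamide | COc1cc([C@H]2O[C@H](c3ccc(O[C@H](C)C(=O)N(C)OC)c(OC)c3)[C@@H](C)[C@H]2C)ccc1OS(=O)(=O)c1ccc(C)cc1 | intermediate
23 | [3-methoxy-4-(tosyloxy)phenyl]magnesium chloride, LiCl complex, formed in the flask by bromine–magnesium exchange | COc1cc([Mg]Cl)ccc1OS(=O)(=O)c1ccc(C)cc1 | intermediate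
24 | 4-[(2R)-2-{2-methoxy-4-[(2S,3S,4R,5S)-5-[3-methoxy-4-(tosyloxy)phenyl]-3,4-dimethyloxolan-2-yl]phenoxy}propanoyl]-2-methoxyphenyl 4-methylbenzenesulfonate, ring C ketone | COc1cc([C@H]2O[C@H](c3ccc(O[C@H](C)C(=O)c4ccc(OS(=O)(=O)c5ccc(C)cc5)c(OC)c4)c(OC)c3)[C@@H](C)[C@H]2C)ccc1OS(=O)(=O)c1ccc(C)cc1 | intermediate
25 | bis-tosylate of the target, erythro (1S,2R) side chain | COc1cc([C@H]2O[C@H](c3ccc(O[C@H](C)[C@@H](O)c4ccc(OS(=O)(=O)c5ccc(C)cc5)c(OC)c4)c(OC)c3)[C@@H](C)[C@H]2C)ccc1OS(=O)(=O)c1ccc(C)cc1 | intermediate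
26 | 4-[(2S,3R,4S,5S)-5-{4-[(1S,2R)-1-hydroxy-1-(4-hydroxy-3-methoxyphenyl)propan-2-yl]oxy-3-methoxyphenyl}-3,4-dimethyloxolan-2-yl]-2-methoxyphenol | COc1cc([C@H]2O[C@H](c3ccc(O[C@H](C)[C@@H](O)c4ccc(O)c(OC)c4)c(OC)c3)[C@@H](C)[C@H]2C)ccc1O | target

Total step count: 17. Longest linear sequence: 15 steps (1, 2, 3, 5, 6, 7, 8, 10, 11, 12, 13, 14, 15, 16, 17); steps 4 and 9 prepare the two aryl bromides.

Steps most likely to fail

Step 11. What may go wrong: ionisation of the benzylic mesylate competing with backside attack, which would leak towards the 2,3-trans isomer, β-elimination across C2–C3, or incomplete Felkin control at C5. The fallback sets out from 13 and comes back to the route at 18; it closes the ring by SN1 at C5 instead of SN2 at C2. Warming 13 in wet MeCN lets the amide oxygen displace the mesylate with inversion, and hydrolysis of the iminium ether should give the C2-epimeric lactone F1, in which ring A is already cis to the C3 methyl group. The aryllithium F2 (from 14 and n-BuLi, THF, −78 °C) adds once to F1 to give the cyclic hemiketal F3. NaBH4 in MeOH reduces F3 through its open hydroxy-ketone form to the 1,4-diol F4, whose C5 configuration does not matter. Catalytic p-TsOH in CH2Cl2 then ionises the electron-rich ring B benzylic alcohol; capture of the C5 cation by the C2 hydroxyl under thermodynamic control places ring B trans to the C4 methyl group and gives 18, while C2 stays fixed because its tosyloxy-substituted ring A does not ionise.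

Step 10. What may go wrong: loss of the benzylic mesylate during the organomagnesium step, by participation of the amide oxygen or of the magnesium hemiaminal oxygen (a premature inverting closure) or by elimination. The fallback sets out from 11 and comes back to the route at 16; the sulfonate is introduced only after the carbonyl chemistry. The aryllithium F2 described above adds once to lactone 11 at −78 °C, the lithium lactolate resisting a second addition, to give the hydroxy ketone F5, which equilibrates with its cyclic hemiketal. Ms2O and Et3N at −40 °C should then sulfonylate the secondary benzylic hydroxyl of the open form and give 16.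

Step 16. What may go wrong: weak chelation by the aryl ether oxygen and therefore poor facial selectivity, with contamination by the threo isomer. The fallback sets out from 24 and comes back to the route at 26; the carbinol is set by Felkin–Anh control and then inverted. LiBH(s-Bu)3 in THF at −78 °C attacks anti to the aryloxy group and should give the threo alcohol F6 (7''R,8''R). Mitsunobu esterification with 4-nitrobenzoic acid (PPh3, DIAD, THF) inverts C7'' and gives the erythro 4-nitrobenzoate F7. The KOH/MeOH treatment of step 17 then cleaves this ester together with both tosylates and gives 26 directly.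

Further compounds
F1 | step 11 | (3S,4R,5S)-5-[3-methoxy-4-(tosyloxy)phenyl]-3,4-dimethyloxolan-2-one, all-cis lactone | COc1cc([C@H]2OC(=O)[C@@H](C)[C@H]2C)ccc1OS(=O)(=O)c1ccc(C)cc1
F2 | step 11 | [4-(benzyloxy)-3-methoxyphenyl]lithium | COc1cc([Li])ccc1OCc1ccccc1
F3 | step 11 | (3S,4R,5S)-2-[4-(benzyloxy)-3-methoxyphenyl]-5-[3-methoxy-4-(tosyloxy)phenyl]-3,4-dimethyloxolan-2-ol, anomeric mixture | COc1cc([C@H]2OC(O)(c3ccc(OCc4ccccc4)c(OC)c3)[C@@H](C)[C@H]2C)ccc1OS(=O)(=O)c1ccc(C)cc1
F4 | step 11 | 4-[(1S,2R,3S)-4-[4-(benzyloxy)-3-methoxyphenyl]-1,4-dihydroxy-2,3-dimethylbutyl]-2-methoxyphenyl 4-methylbenzenesulfonate, epimers at the ring B carbinol | COc1cc([C@@H](O)[C@H](C)[C@H](C)C(O)c2ccc(OCc3ccccc3)c(OC)c2)ccc1OS(=O)(=O)c1ccc(C)cc1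
F5 | step 10 | 4-[(1R,2R,3S)-4-[4-(benzyloxy)-3-methoxyphenyl]-1-hydroxy-2,3-dimethyl-4-oxobutyl]-2-methoxyphenyl 4-methylbenzenesulfonate | COc1cc([C@H](O)[C@H](C)[C@H](C)C(=O)c2ccc(OCc3ccccc3)c(OC)c2)ccc1OS(=O)(=O)c1ccc(C)cc1
F6 | step 16 | threo (1R,2R) epimer of 25 at the ring C carbinol | COc1cc([C@H]2O[C@H](c3ccc(O[C@H](C)[C@H](O)c4ccc(OS(=O)(=O)c5ccc(C)cc5)c(OC)c4)c(OC)c3)[C@@H](C)[C@H]2C)ccc1OS(=O)(=O)c1ccc(C)cc1
F7 | step 16 | erythro (1S,2R) 4-nitrobenzoate of 25 | COc1cc([C@H]2O[C@H](c3ccc(O[C@H](C)[C@@H](OC(=O)c6ccc([N+](=O)[O-])cc6)c4ccc(OS(=O)(=O)c5ccc(C)cc5)c(OC)c4)c(OC)c3)[C@@H](C)[C@H]2C)ccc1OS(=O)(=O)c1ccc(C)cc1
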